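**Retrosynthetic overview**
- The seven-membered ring and the spiro quaternary carbon are closed together in the last step. A dehydrogenative phenol–arene coupling joins the para carbon of the syringyl ring to C2 of the trimethoxyphenyl ring of an open-chain phenol acetate, as in the presumed plant phenol coupling. It is the only ring-forming step.
- The open chain comes from a homoallylic alcohol and 4-bromo-2,6-dimethoxyphenol by a catalyst-controlled anti-Markovnikov hydroarylation, which makes the CH2–aryl bond and the third stereocentre at once.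
- The homoallylic alcohol (first two stereocentres) comes from 3,4,5-trimethoxybenzaldehyde and a (Z)-2-methylbut-2-enylsilane (isoprene + HSiCl3) by a diamine-controlled syn-crotylation.
- Both benzene rings are bought, and no separate protecting-group step is used.

Assumption: the SMILES is read as acetoxy carbon R, adjacent CH(CH3) S, next CH(CH3) R (all-syn triad in zigzag); the spiro carbon is not a stereocentre because the dienone is symmetric.

**Step 1**
Reactants: 1 isoprene; 2 trichlorosilane
Product: 3 (Z)-trichloro(2-methylbut-2-en-1-yl)silane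
Conditions: Pd(PPh3)4 (0.2 mol%), neat, sealed tube, 80 °C; distil
Reagents that add atoms: none
Why: Palladium-catalysed 1,4-hydrosilylation of a 1,3-diene: H goes to the unsubstituted terminus and Si to the CH2 next to the methyl-bearing carbon through an allyl-palladium formed from the cisoid diene, which gives the Z allylsilane; no stereocentre is formed.

**Step 2**
Reactants: 3 (Z)-trichloro(2-methylbut-2-en-1-yl)silane; 4 (1S,2S)-N,N'-bis(4-bromobenzyl)cyclohexane-1,2-diamine; 5 3,4,5-trimethoxybenzaldehyde
Product: 7 (1R,2S)-2,3-dimethyl-1-(3,4,5-trimethoxyphenyl)but-3-en-1-ol, via chiral crotylsilane 6 (not isolated)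
Conditions: DBU (2 equiv), CH2Cl2, 0 °C to rt, pentane, filter; then 5, CH2Cl2, 0 °C, 24 h; aq. HCl, then NaOH (4 recovered)
Reagents that add atoms: none
Why: Leighton-type strained-silacycle crotylation through a closed chair transition state: the Z geometry is translated into the 1,2-syn relationship and the C2-symmetric diamine directs attack to the Re face of the aldehyde, giving 1R,2S (the face sense is confirmed once by Mosher analysis; the antipodal diamine is equally available).

**Step 3**
Reactants: 7 (1R,2S)-2,3-dimethyl-1-(3,4,5-trimethoxyphenyl)but-3-en-1-ol; 8 4-bromo-2,6-dimethoxyphenol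
Product: 12 (1R,2S,3R)-4-(4-hydroxy-3,5-dimethoxyphenyl)-2,3-dimethyl-1-(3,4,5-trimethoxyphenyl)butan-1-ol, via alkenyl silyl ether 9 (not isolated), via bromoaryl silyl ether 10 (not isolated), via coupled bis-silyl ether 11 (not isolated)
Conditions: Me(MeO)2SiH (5 equiv), Cu(OAc)2 (5 mol%), (R)-DTBM-SEGPHOS (5.5 mol%), THF, rt until H2 evolution stops; then [Pd(cinnamyl)Cl]2 (2 mol%), BrettPhos (4.4 mol%), NaOSiMe3 (2 equiv), 45 °C; then K2CO3, MeOH, rt
Reagents that add atoms: none
Why: CuH/Pd dual-catalytic anti-Markovnikov hydroarylation: both O–H groups are first capped in the flask as silyl ethers, the bulky ligand-bound CuH adds across the 1,1-disubstituted alkene (Cu to CH2, H to C3) on the face dictated by the ligand, which sets C3 as R with the two methyls syn (against the anti preference of the allylic centre; the ligand antipode is used if a test run shows the C3 epimer), and stereoretentive Cu-to-Pd transmetalation with C–C reductive elimination attaches ring B.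

**Step 4**
Reactants: 12 (1R,2S,3R)-4-(4-hydroxy-3,5-dimethoxyphenyl)-2,3-dimethyl-1-(3,4,5-trimethoxyphenyl)butan-1-ol
Product: 14 (1R,2S,3R)-4-(4-hydroxy-3,5-dimethoxyphenyl)-2,3-dimethyl-1-(3,4,5-trimethoxyphenyl)butyl acetate, via diacetate 13 (not isolated)
Conditions: Ac2O (4 equiv), Et3N, DMAP (10 mol%), CH2Cl2, rt; then pyrrolidine (6 equiv), 0 °C to rt
Reagents that add atoms: acetic anhydride, CC(=O)OC(C)=O
Why: DMAP-catalysed acylation of both hydroxyls followed by chemoselective aminolysis of the aryl acetate (phenoxide leaving group) in the presence of the hindered secondary alkyl acetate; no C–O bond at a stereocentre is broken, so all three centres are retained.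

**Step 5**
Reactants: 14 (1R,2S,3R)-4-(4-hydroxy-3,5-dimethoxyphenyl)-2,3-dimethyl-1-(3,4,5-trimethoxyphenyl)butyl acetate
Product: 15 (7R,8S,9R)-2,3,3',4,5'-pentamethoxy-7,8-dimethyl-4'-oxo-6,7,8,9-tetrahydrospiro[benzo[7]annulene-5,1'-cyclohexa[2,5]dien]-9-yl acetate (target)
Conditions: PhI(OAc)2 (1.1 equiv), CF3CH2OH (5 mM), −40 °C to −10 °C
Reagents that add atoms: none
Why: Kita-type hypervalent-iodine oxidative phenol dearomatisation (para-ipso phenol–arene coupling, the laboratory counterpart of the presumed biosynthetic coupling): ligand exchange at the phenol oxygen and loss of PhI give a phenoxonium-type cation that C2 of ring A (ortho and para to methoxy groups) captures at the para carbon to close the seven-membered ring, loss of H+ restores ring A, no stereocentre is formed (the spiro carbon is not stereogenic), and low temperature, high dilution and the absence of strong acid hold back the dienone–phenol shift and ionisation of the benzylic acetate.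

**Compound list**
1 | isoprene (2-methylbuta-1,3-diene) | C=CC(C)=C | starting material
2 | trichlorosilane | Cl[SiH](Cl)Cl | starting material
3 | (Z)-trichloro(2-methylbut-2-en-1-yl)silane | C/C=C(C)\C[Si](Cl)(Cl)Cl | intermediate
4 | (1S,2S)-N,N'-bis(4-bromobenzyl)cyclohexane-1,2-diamine | Brc1ccc(CN[C@H]2CCCC[C@@H]2NCc2ccc(Br)cc2)cc1 | starting material
5 | 3,4,5-trimethoxybenzaldehyde | COc1cc(C=O)cc(OC)c1OC | starting material
6 | (3aS,7aS)-1,3-bis(4-bromobenzyl)-2-chloro-2-[(Z)-2-methylbut-2-en-1-yl]octahydro-1H-1,3,2-benzodiazasilole | C/C=C(C)\C[Si]1(Cl)N(Cc2ccc(Br)cc2)[C@H]2CCCC[C@@H]2N1Cc1ccc(Br)cc1 | intermediate (not isolated)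
7 | (1R,2S)-2,3-dimethyl-1-(3,4,5-trimethoxyphenyl)but-3-en-1-ol | C=C(C)[C@H](C)[C@@H](O)c1cc(OC)c(OC)c(OC)c1 | intermediate
8 | 4-bromo-2,6-dimethoxyphenol | COc1cc(Br)cc(OC)c1O | starting material
9 | {[(1R,2S)-2,3-dimethyl-1-(3,4,5-trimethoxyphenyl)but-3-en-1-yl]oxy}dimethoxy(methyl)silane | C=C(C)[C@H](C)[C@@H](O[Si](C)(OC)OC)c1cc(OC)c(OC)c(OC)c1 | intermediate (not isolated)
10 | (4-bromo-2,6-dimethoxyphenoxy)dimethoxy(methyl)silane | COc1cc(Br)cc(OC)c1O[Si](C)(OC)OC | intermediate (not isolated)
11 | bis[dimethoxy(methyl)silyl] ether of 12 (alkyl O and aryl O both silylated; 1R,2S,3R) | COc1cc(C[C@@H](C)[C@H](C)[C@@H](O[Si](C)(OC)OC)c2cc(OC)c(OC)c(OC)c2)cc(OC)c1O[Si](C)(OC)OC | intermediate (not isolated)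
12 | (1R,2S,3R)-4-(4-hydroxy-3,5-dimethoxyphenyl)-2,3-dimethyl-1-(3,4,5-trimethoxyphenyl)butan-1-ol | COc1cc(C[C@@H](C)[C@H](C)[C@@H](O)c2cc(OC)c(OC)c(OC)c2)cc(OC)c1O | intermediate
13 | (1R,2S,3R)-4-(4-acetoxy-3,5-dimethoxyphenyl)-2,3-dimethyl-1-(3,4,5-trimethoxyphenyl)butyl acetate | COc1cc(C[C@@H](C)[C@H](C)[C@@H](OC(C)=O)c2cc(OC)c(OC)c(OC)c2)cc(OC)c1OC(C)=O | intermediate (not isolated)
14 | (1R,2S,3R)-4-(4-hydroxy-3,5-dimethoxyphenyl)-2,3-dimethyl-1-(3,4,5-trimethoxyphenyl)butyl acetate | COc1cc(C[C@@H](C)[C@H](C)[C@@H](OC(C)=O)c2cc(OC)c(OC)c(OC)c2)cc(OC)c1O | intermediate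
15 | (7R,8S,9R)-2,3,3',4,5'-pentamethoxy-7,8-dimethyl-4'-oxo-6,7,8,9-tetrahydrospiro[benzo[7]annulene-5,1'-cyclohexa[2,5]dien]-9-yl acetate | COC1=CC2(C=C(OC)C1=O)C[C@@H](C)[C@H](C)[C@@H](OC(C)=O)c1cc(OC)c(OC)c(OC)c12 | target

**Step count**
Total steps: 5. Longest linear sequence: 5 (1 → 3 → 7 → 12 → 14 → 15).

**Three steps most likely to fail, with fallbacks**

Step 5 (oxidative spirocyclisation). The risks are solvent capture at the para carbon, a dienone–phenol shift to the eight-membered biaryl, and loss of the benzylic acetate. The fallback sets out from 14 and comes back at 15, and it separates oxidation from C–C bond formation. Compound 14 is oxidised with PhI(OAc)2 in MeOH at 0 °C, so that methanol deliberately captures the para carbon and gives the isolable quinol methyl ether F1. F1 is then ionised without any oxidant (TMSOTf, 2,6-di-tert-butylpyridine, CH2Cl2, −78 °C). The same cation forms under non-oxidising conditions and closes onto ring A by ipso-Friedel–Crafts alkylation to give 15.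

Step 3 (hydroarylation). The risks are that the catalyst must override the substrate's anti preference at C3, and that two O–H groups are carried as in-flask silyl ethers. The fallback sets out from 7 and comes back at 12, and it separates arylation from stereocontrol. A Mizoroki–Heck reaction of 7 with 8 (Pd(OAc)2, P(o-tol)3, K2CO3, DMF, 100 °C) gives the E trisubstituted styrene F2. Its C=C bond is then hydrogenated under catalyst control with [Ir(cod)((S)-tBu-PHOX)][B(C6H3(CF3)2)4] (H2 50 bar, CH2Cl2, rt; ligand antipode chosen for the 3R product) to give 12.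

Step 2 (asymmetric 2-methylcrotylation). The risks are the enantio- and syn-selectivity of a 2-substituted crotylsilane with an electron-rich aldehyde, and the face sense of the diamine. The fallback sets out from 5 and comes back at 7, and it replaces allyl transfer by an auxiliary aldol. An Evans syn-aldol of 5 with the boron enolate of (R)-4-benzyl-3-propionyloxazolidin-2-one (Bu2BOTf, iPr2NEt, CH2Cl2, −78 °C) gives the syn-aldol imide F3. Transamidation with MeNH(OMe)·HCl/AlMe3 gives the Weinreb amide F4. MeMgBr (THF, 0 °C) gives the β-hydroxy methyl ketone F5. Methylenation with Ph3P=CH2 (2.5 equiv, THF, 0 °C) gives 7.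

**Further compounds**
F1 | step 5 | (1R,2S,3R)-2,3-dimethyl-4-(1,3,5-trimethoxy-4-oxocyclohexa-2,5-dien-1-yl)-1-(3,4,5-trimethoxyphenyl)butyl acetate | COC1=CC(OC)(C[C@@H](C)[C@H](C)[C@@H](OC(C)=O)c2cc(OC)c(OC)c(OC)c2)C=C(OC)C1=O
F2 | step 3 | (1R,2S,E)-4-(4-hydroxy-3,5-dimethoxyphenyl)-2,3-dimethyl-1-(3,4,5-trimethoxyphenyl)but-3-en-1-ol | COc1cc(/C=C(\C)[C@H](C)[C@@H](O)c2cc(OC)c(OC)c(OC)c2)cc(OC)c1O
F3 | step 2 | (R)-4-benzyl-3-[(2R,3R)-3-hydroxy-2-methyl-3-(3,4,5-trimethoxyphenyl)propanoyl]oxazolidin-2-one | O=C([C@H](C)[C@@H](O)c1cc(OC)c(OC)c(OC)c1)N1[C@H](Cc2ccccc2)COC1=O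
F4 | step 2 | (2R,3R)-3-hydroxy-N-methoxy-N,2-dimethyl-3-(3,4,5-trimethoxyphenyl)propanamide | CON(C)C(=O)[C@H](C)[C@@H](O)c1cc(OC)c(OC)c(OC)c1
F5 | step 2 | (3R,4R)-4-hydroxy-3-methyl-4-(3,4,5-trimethoxyphenyl)butan-2-one | CC(=O)[C@H](C)[C@@H](O)c1cc(OC)c(OC)c(OC)c1
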